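## Retrosynthetic overview

- Last operations: free acid from its allyl ester; 1-OH by γ-oxygenation of the ring dienolate; 4-ketone by allylic oxidation. This is the oxidation order of the fungal pathway (α-ionylidene acid → 4'-oxo → 1'-deoxy-ABA → ABA).
- Side arm: ester bond between the ring CH2OH and (S)-3-hydroxy-3-methylglutaric acid monomethyl ester, made by enzymatic desymmetrisation of the dimethyl ester.
- The only ring (one cyclohexene, formed once, mid-route): cyclase-type cation–olefin cyclisation of an acyclic farnesoate-type (2Z,4E,6E)-trienoate, forming C1–C6 and the 2-ene. It is initiated by an (R)-2,2-disubstituted epoxide in place of H+, so the methyl oxygen and the quaternary C-6 stereocentre arise in the ring-forming event.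
- Acyclic trienoate: C10 epoxy-enal plus methyl 3-methylbut-2-enoate (γ-aldol, lactone, eliminative opening sets 2Z,4E).
- Epoxy-enal: from geranyl acetate by SeO2 hydroxylation, Sharpless epoxidation, hydride opening, oxirane closure and MnO2 oxidation.

Assumption: the target is taken exactly as the SMILES reads, i.e. (1R,6S) ring centres (acyloxymethyl cis to the dienoic acid chain, trans to the 1-OH), (3R) glutarate, 2Z,4E chain; pig liver esterase is taken to give the (S)-half ester, and L-(+)-tartrate the (2S,3S)-epoxy alcohol, both as I recall them reported.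

## Route

Step 1
Reactants: 1 geranyl acetate [(2E)-3,7-dimethylocta-2,6-dien-1-yl acetate]
Product: 2 (2E,6E)-8-hydroxy-3,7-dimethylocta-2,6-dien-1-yl acetate
Conditions: SeO2 (0.2 equiv), t-BuOOH (70% aq., 3 equiv), CH2Cl2, rt
Reagents that add atoms: tert-butyl hydroperoxide, CC(C)(C)OO (terminal oxidant; the O atom is passed on by catalytic selenium dioxide, O=[Se]=O)
Why: SeO2/t-BuOOH allylic hydroxylation (ene reaction then [2,3]-shift) attacks the (E)-methyl of the more electron-rich 6,7-olefin and gives the E allylic alcohol, the 2,3-olefin being deactivated by the allylic acetate.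

Step 2
Reactants: 2 (2E,6E)-8-hydroxy-3,7-dimethylocta-2,6-dien-1-yl acetate
Product: 3 (2E)-5-[(2S,3S)-3-(hydroxymethyl)-3-methyloxiran-2-yl]-3-methylpent-2-en-1-yl acetate
Conditions: Ti(OiPr)4 (10 mol%), L-(+)-DET (12 mol%), t-BuOOH (2 equiv), 4 Å MS, CH2Cl2, −20 °C
Reagents that add atoms: tert-butyl hydroperoxide, CC(C)(C)OO
Why: Sharpless asymmetric epoxidation, in which the C-8 hydroxyl binds the Ti–tartrate catalyst and L-(+)-DET delivers oxygen to the face that gives the (2S,3S)-epoxy alcohol (the sense found for E-2-alkenols), fixing the oxygen-bearing tertiary carbon that becomes ring C-6.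

Step 3
Reactants: 3 (2E)-5-[(2S,3S)-3-(hydroxymethyl)-3-methyloxiran-2-yl]-3-methylpent-2-en-1-yl acetate
Product: 4 (2E,7R)-3,7-dimethyloct-2-ene-1,7,8-triol
Conditions: LiAlH4, THF, 0 °C → rt; H2O/NaOH work-up
Reagents that add atoms: none
Why: Regioselective hydride opening of a 2,3-epoxy alcohol at the less substituted epoxide carbon (SN2) leaves the C–O bond of the tertiary centre untouched (retention, 7R by CIP) and reduces off the acetate in the same operation.

Step 4
Reactants: 4 (2E,7R)-3,7-dimethyloct-2-ene-1,7,8-triol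
Product: 6 (2E)-3-methyl-6-[(2R)-2-methyloxiran-2-yl]hex-2-en-1-ol, via primary monotosylate 5 (not isolated)
Conditions: Bu2SnO (2 mol%), TsCl (1.05 equiv), Et3N, CH2Cl2, 0 °C; then K2CO3, MeOH, rt
Reagents that add atoms: none
Why: Stannylene-mediated sulfonylation is selective for the primary OH of the 1,2-diol over the isolated allylic OH, and the tertiary alkoxide then closes the oxirane by intramolecular Williamson displacement without touching the stereocentre (2R epoxide).

Step 5
Reactants: 6 (2E)-3-methyl-6-[(2R)-2-methyloxiran-2-yl]hex-2-en-1-ol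
Product: 7 (2E)-3-methyl-6-[(2R)-2-methyloxiran-2-yl]hex-2-enal
Conditions: activated MnO2 (excess), CH2Cl2, rt
Reagents that add atoms: none
Why: MnO2 oxidises only the allylic alcohol to the enal (chemoselective allylic alcohol oxidation), with retention of the E olefin and no effect on the epoxide.

Step 6
Reactants: 7 (2E)-3-methyl-6-[(2R)-2-methyloxiran-2-yl]hex-2-enal; 8 methyl 3-methylbut-2-enoate
Product: 12 prop-2-en-1-yl (2Z,4E,6E)-3,7-dimethyl-10-[(2R)-2-methyloxiran-2-yl]deca-2,4,6-trienoate, via γ-aldol adduct 9 (not isolated), via dihydropyranone 10 (not isolated), via potassium trienoate 11 (not isolated)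
Conditions: LDA (1.1 equiv), THF, −78 °C → rt; then KOtBu (1.5 equiv), 0 °C → rt; then allyl bromide (3 equiv), DMF, rt
Reagents that add atoms: allyl bromide, C=CCBr
Why: Vinylogous (γ-selective on warming) aldol of the lithium dienolate of 8 onto the enal, lactonisation to the 5,6-dihydropyran-2-one, E1cB eliminative ring opening that gives the 2Z (held by the ring) 4E dienoate as in the lactone route to 13-cis-retinoic acid, and SN2 O-allylation of the carboxylate, all in one pot under basic conditions that the hindered epoxide tolerates.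

Step 7
Reactants: 12 prop-2-en-1-yl (2Z,4E,6E)-3,7-dimethyl-10-[(2R)-2-methyloxiran-2-yl]deca-2,4,6-trienoate
Product: 13 prop-2-en-1-yl (2Z,4E)-5-[(1RS,6R)-6-(hydroxymethyl)-2,6-dimethylcyclohex-2-en-1-yl]-3-methylpenta-2,4-dienoate
Conditions: Ph4PBF4 (10 mol%), HFIP (0.01 M), 0 °C → rt
Reagents that add atoms: none
Why: Proposed new method: hydrogen-bond activation by HFIP lets the 6,7-π-bond open the 2,2-disubstituted oxirane at its tertiary carbon in an SN2-like, chair-type 6-endo cation–olefin cyclisation with inversion, so the (R)-epoxide carbon becomes the quaternary ring carbon carrying CH3 and CH2OH in the required absolute sense, and the tertiary C-2 cation (kept on the six-ring path by the dienoate, as in pseudoionone → α-ionone) loses H-3 to give the 2-ene; the closest known reaction types are epoxide-initiated cation–olefin polycyclisation in HFIP and the acid cyclisation of pseudoionone-type polyenes to α-ionone-type rings.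

Step 8
Reactants: 14 dimethyl 3-hydroxy-3-methylpentanedioate
Product: 15 (3S)-3-hydroxy-5-methoxy-3-methyl-5-oxopentanoic acid
Conditions: pig liver esterase, 0.1 M phosphate buffer pH 8 (pH-stat, 1 M NaOH), 25 °C; then HCl to pH 2
Reagents that add atoms: water, O
Why: Enzymatic desymmetrisation, in which the esterase hydrolyses one enantiotopic ester arm of the prochiral diester and sets the glutarate stereocentre as the (S)-half ester.

Step 9
Reactants: 13 prop-2-en-1-yl (2Z,4E)-5-[(1RS,6R)-6-(hydroxymethyl)-2,6-dimethylcyclohex-2-en-1-yl]-3-methylpenta-2,4-dienoate; 15 (3S)-3-hydroxy-5-methoxy-3-methyl-5-oxopentanoic acid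
Product: 16 prop-2-en-1-yl (2Z,4E)-5-[(1RS,6R)-6-({[(3R)-3-hydroxy-5-methoxy-3-methyl-5-oxopentanoyl]oxy}methyl)-2,6-dimethylcyclohex-2-en-1-yl]-3-methylpenta-2,4-dienoate
Conditions: EDC·HCl (1.3 equiv), DMAP (0.2 equiv), CH2Cl2, 0 °C → rt
Reagents that add atoms: none
Why: Steglich-type carbodiimide/DMAP esterification joins the only free CO2H of 15 to the only primary OH of 13 (the tertiary OH of 15 is too hindered to compete) and touches no stereocentre, the glutarate centre becoming 3R by CIP only.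

Step 10
Reactants: 16 prop-2-en-1-yl (2Z,4E)-5-[(1RS,6R)-6-({[(3R)-3-hydroxy-5-methoxy-3-methyl-5-oxopentanoyl]oxy}methyl)-2,6-dimethylcyclohex-2-en-1-yl]-3-methylpenta-2,4-dienoate
Product: 17 prop-2-en-1-yl (2Z,4E)-5-[(1RS,6R)-6-({[(3R)-3-hydroxy-5-methoxy-3-methyl-5-oxopentanoyl]oxy}methyl)-2,6-dimethyl-4-oxocyclohex-2-en-1-yl]-3-methylpenta-2,4-dienoate
Conditions: Rh2(cap)4 (1 mol%), t-BuOOH (70% aq., 5 equiv), CH2Cl2, rt
Reagents that add atoms: tert-butyl hydroperoxide, CC(C)(C)OO
Why: Dirhodium caprolactamate/t-BuOOH allylic oxidation (tert-butylperoxyl hydrogen abstraction) turns the ring allylic CH2 (C-4) into the enone as in α-ionone → 3-oxo-α-ionone, the hindered tertiary H-1, the electron-poor dienoate and the ester groups being left alone.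

Step 11
Reactants: 17 prop-2-en-1-yl (2Z,4E)-5-[(1RS,6R)-6-({[(3R)-3-hydroxy-5-methoxy-3-methyl-5-oxopentanoyl]oxy}methyl)-2,6-dimethyl-4-oxocyclohex-2-en-1-yl]-3-methylpenta-2,4-dienoate
Product: 19 prop-2-en-1-yl (2Z,4E)-5-[(1R,6S)-1-hydroxy-6-({[(3R)-3-hydroxy-5-methoxy-3-methyl-5-oxopentanoyl]oxy}methyl)-2,6-dimethyl-4-oxocyclohex-2-en-1-yl]-3-methylpenta-2,4-dienoate, via 1-hydroperoxide 18 (not isolated)
Conditions: Cs2CO3 (20 mol%), P(OEt)3 (2 equiv), O2 (1 atm), DMSO, rt
Reagents that add atoms: dioxygen, O=O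
Why: Vinylogous enolate autoxidation, in which the base reversibly removes the γ-proton H-1 (activated by the enone and the dienoate), the planar dienolate takes up O2 at C-1 on the face anti to the bulkier CH2O-acyl arm of C-6 (held pseudoaxial to avoid allylic strain with the side chain) and P(OEt)3 reduces the hydroperoxide, so the 1-OH ends trans to the acyloxymethyl group (1R,6S) as in 1'-deoxy-ABA → ABA.

Step 12
Reactants: 19 prop-2-en-1-yl (2Z,4E)-5-[(1R,6S)-1-hydroxy-6-({[(3R)-3-hydroxy-5-methoxy-3-methyl-5-oxopentanoyl]oxy}methyl)-2,6-dimethyl-4-oxocyclohex-2-en-1-yl]-3-methylpenta-2,4-dienoate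
Product: 20 (2Z,4E)-5-[(1R,6S)-1-hydroxy-6-({[(3R)-3-hydroxy-5-methoxy-3-methyl-5-oxopentanoyl]oxy}methyl)-2,6-dimethyl-4-oxocyclohex-2-en-1-yl]-3-methylpenta-2,4-dienoic acid (CNP0274837.1)
Conditions: Pd(PPh3)4 (5 mol%), morpholine (3 equiv), THF, rt; dilute citric acid work-up
Reagents that add atoms: none
Why: Tsuji–Trost deallylation, in which Pd(0) ionises only the allyl ester and morpholine traps the π-allyl, freeing the dienoic acid under neutral conditions that leave the methyl ester, the neopentyl ester, both tertiary alcohols and all stereocentres untouched.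

## Compound list

1 | geranyl acetate, (2E)-3,7-dimethylocta-2,6-dien-1-yl acetate | CC(=O)OC/C=C(C)/CCC=C(C)C | starting material
2 | (2E,6E)-8-hydroxy-3,7-dimethylocta-2,6-dien-1-yl acetate | CC(=O)OC/C=C(C)/CC/C=C(C)/CO | intermediate
3 | (2E)-5-[(2S,3S)-3-(hydroxymethyl)-3-methyloxiran-2-yl]-3-methylpent-2-en-1-yl acetate | OC[C@]1(C)O[C@H]1CC/C(C)=C/COC(C)=O | intermediate
4 | (2E,7R)-3,7-dimethyloct-2-ene-1,7,8-triol | OC/C=C(C)/CCC[C@@](C)(O)CO | intermediate
5 | (2R,6E)-2,8-dihydroxy-2,6-dimethyloct-6-en-1-yl 4-methylbenzenesulfonate | Cc1ccc(cc1)S(=O)(=O)OC[C@](C)(O)CCC/C(C)=C/CO | intermediate (not isolated)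
6 | (2E)-3-methyl-6-[(2R)-2-methyloxiran-2-yl]hex-2-en-1-ol | OC/C=C(C)/CCC[C@]1(C)CO1 | intermediate
7 | (2E)-3-methyl-6-[(2R)-2-methyloxiran-2-yl]hex-2-enal | O=C/C=C(C)/CCC[C@]1(C)CO1 | intermediate
8 | methyl 3-methylbut-2-enoate | COC(=O)C=C(C)C | starting material
9 | methyl (2Z,6E)-5-hydroxy-3,7-dimethyl-10-[(2R)-2-methyloxiran-2-yl]deca-2,6-dienoate (5RS; present as its lithium alkoxide) | COC(=O)/C=C(C)\CC(O)/C=C(C)/CCC[C@]1(C)CO1 | intermediate (not isolated)
10 | 4-methyl-6-{(1E)-2-methyl-5-[(2R)-2-methyloxiran-2-yl]pent-1-en-1-yl}-5,6-dihydro-2H-pyran-2-one (6RS) | CC1=CC(=O)OC(C1)/C=C(C)/CCC[C@]2(C)CO2 | intermediate (not isolated)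
11 | potassium (2Z,4E,6E)-3,7-dimethyl-10-[(2R)-2-methyloxiran-2-yl]deca-2,4,6-trienoate | [K+].[O-]C(=O)/C=C(C)\C=C\C=C(C)\CCC[C@]1(C)CO1 | intermediate (not isolated)
12 | prop-2-en-1-yl (2Z,4E,6E)-3,7-dimethyl-10-[(2R)-2-methyloxiran-2-yl]deca-2,4,6-trienoate | C=CCOC(=O)/C=C(C)\C=C\C=C(C)\CCC[C@]1(C)CO1 | intermediate
13 | prop-2-en-1-yl (2Z,4E)-5-[(1RS,6R)-6-(hydroxymethyl)-2,6-dimethylcyclohex-2-en-1-yl]-3-methylpenta-2,4-dienoate (C-1 epimers, both converge in step 11) | OC[C@]1(C)CCC=C(C)C1/C=C/C(C)=C\C(=O)OCC=C | intermediate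
14 | dimethyl 3-hydroxy-3-methylpentanedioate | COC(=O)CC(C)(O)CC(=O)OC | starting material
15 | (3S)-3-hydroxy-5-methoxy-3-methyl-5-oxopentanoic acid | COC(=O)C[C@@](C)(O)CC(=O)O | intermediate
16 | prop-2-en-1-yl (2Z,4E)-5-[(1RS,6R)-6-({[(3R)-3-hydroxy-5-methoxy-3-methyl-5-oxopentanoyl]oxy}methyl)-2,6-dimethylcyclohex-2-en-1-yl]-3-methylpenta-2,4-dienoate | COC(=O)C[C@@](C)(O)CC(=O)OC[C@]1(C)CCC=C(C)C1/C=C/C(C)=C\C(=O)OCC=C | intermediate
17 | prop-2-en-1-yl (2Z,4E)-5-[(1RS,6R)-6-({[(3R)-3-hydroxy-5-methoxy-3-methyl-5-oxopentanoyl]oxy}methyl)-2,6-dimethyl-4-oxocyclohex-2-en-1-yl]-3-methylpenta-2,4-dienoate | COC(=O)C[C@@](C)(O)CC(=O)OC[C@]1(C)CC(=O)C=C(C)C1/C=C/C(C)=C\C(=O)OCC=C | intermediate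
18 | prop-2-en-1-yl (2Z,4E)-5-[(1R,6S)-1-hydroperoxy-6-({[(3R)-3-hydroxy-5-methoxy-3-methyl-5-oxopentanoyl]oxy}methyl)-2,6-dimethyl-4-oxocyclohex-2-en-1-yl]-3-methylpenta-2,4-dienoate | COC(=O)C[C@@](C)(O)CC(=O)OC[C@]1(C)CC(=O)C=C(C)[C@]1(OO)/C=C/C(C)=C\C(=O)OCC=C | intermediate (not isolated)
19 | prop-2-en-1-yl (2Z,4E)-5-[(1R,6S)-1-hydroxy-6-({[(3R)-3-hydroxy-5-methoxy-3-methyl-5-oxopentanoyl]oxy}methyl)-2,6-dimethyl-4-oxocyclohex-2-en-1-yl]-3-methylpenta-2,4-dienoate | COC(=O)C[C@@](C)(O)CC(=O)OC[C@]1(C)CC(=O)C=C(C)[C@]1(O)/C=C/C(C)=C\C(=O)OCC=C | intermediate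
20 | (2Z,4E)-5-[(1R,6S)-1-hydroxy-6-({[(3R)-3-hydroxy-5-methoxy-3-methyl-5-oxopentanoyl]oxy}methyl)-2,6-dimethyl-4-oxocyclohex-2-en-1-yl]-3-methylpenta-2,4-dienoic acid | COC(=O)C[C@@](C)(O)CC(=O)OC[C@]1(C)CC(=O)C=C(C)[C@]1(O)/C=C/C(C)=C\C(=O)O | target

## Step count and weak points

Total steps: 12. Longest linear sequence: 11 (steps 1–7 and 9–12); step 8 is a one-step side branch.

Most likely to fail, in this order:

First, step 7, the epoxide-initiated cyclisation. The attacking olefin is the end of a conjugated trienoate and is a weak π-nucleophile. The oxirane may instead rearrange to the aldehyde (hydride shift), be opened by HFIP, or open by an SN1 path that erodes the C-6 configuration. The C-2 cation can also give the 1-ene or exocyclic olefin, or be trapped by the new CH2OH as a bridged ether. The fallback cyclises before the dienoate is unveiled, so that the terminating olefin is an ordinary non-conjugated trisubstituted alkene. It sets out from 10, isolated by quenching step 6 with NH4Cl before the KOtBu addition. The same HFIP treatment gives 6-[(1RS,6R)-6-(hydroxymethyl)-2,6-dimethylcyclohex-2-en-1-yl]-4-methyl-5,6-dihydro-2H-pyran-2-one F1. KOtBu (2.2 equiv, THF) then opens the lactone by E1cB to (2Z,4E)-5-[(1RS,6R)-6-(hydroxymethyl)-2,6-dimethylcyclohex-2-en-1-yl]-3-methylpenta-2,4-dienoic acid F2. Cs2CO3/allyl bromide in DMF alkylates only the carboxylate, and the route is rejoined at 13.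

Second, step 11, the γ-hydroxylation. Face selectivity rests only on CH2O-acyl versus CH3 at C-6. Oxygen could also enter at other positions of the extended anion, and the delocalised anion could scramble the 2Z/4E geometry. The fallback replaces the anion by a neutral silyl dienol ether and an electrophilic oxygen donor (vinylogous Rubottom oxidation, as in the 6-hydroxylation of steroidal 3,5-dienol ethers). It sets out from 17. TMSOTf/Et3N (CH2Cl2, 0 °C) gives the bis-trimethylsilyl compound, i.e. the ring 4-silyloxy-1,3-diene with the glutarate OH also silylated, F3. Dimethyldioxirane (acetone, −40 °C) epoxidises the 1,2-olefin anti to the CH2O-acyl arm to give the silyloxy epoxide F4. Aqueous citric acid/MeOH collapses this to the γ-hydroxy enone and removes both silyl groups, rejoining the route at 19.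

Third, step 10, the allylic oxidation. The peroxyl radical may abstract the weak, doubly allylic H-1 or add to the polyene instead of oxidising C-4. The fallback uses exactly that H-1 reactivity and installs both ring oxygens together, as in the classical photo-oxygenation synthesis of abscisic acid. It sets out from 16. NBS (PhCF3, AIBN, 60 °C) gives, through the delocalised C-1 radical, the 3-bromo-cyclohex-1-ene allylic bromide F5. DBU eliminates HBr to the cyclohexa-1,3-diene F6. Singlet oxygen (O2, hν, tetraphenylporphyrin, CH2Cl2, −30 °C) adds across C-1/C-4 anti to the CH2O-acyl arm to give the 1,4-endoperoxide F7. Et3N (Kornblum–DeLaMare rearrangement) converts this to the 1-hydroxy-4-oxo-2-ene, rejoining the route at 19 and bypassing 17 and step 11.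

## Further compounds

F1 | step 7 | 6-[(1RS,6R)-6-(hydroxymethyl)-2,6-dimethylcyclohex-2-en-1-yl]-4-methyl-5,6-dihydro-2H-pyran-2-one (lactone C-6 RS) | OC[C@]1(C)CCC=C(C)C1C2CC(C)=CC(=O)O2
F2 | step 7 | (2Z,4E)-5-[(1RS,6R)-6-(hydroxymethyl)-2,6-dimethylcyclohex-2-en-1-yl]-3-methylpenta-2,4-dienoic acid | OC[C@]1(C)CCC=C(C)C1/C=C/C(C)=C\C(=O)O
F3 | step 11 | prop-2-en-1-yl (2Z,4E)-5-[(6R)-2,6-dimethyl-6-({[(3R)-5-methoxy-3-methyl-5-oxo-3-(trimethylsilyloxy)pentanoyl]oxy}methyl)-4-(trimethylsilyloxy)cyclohexa-1,3-dien-1-yl]-3-methylpenta-2,4-dienoate | COC(=O)C[C@@](C)(O[Si](C)(C)C)CC(=O)OC[C@]1(C)CC(O[Si](C)(C)C)=CC(C)=C1/C=C/C(C)=C\C(=O)OCC=C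
F4 | step 11 | 1,2-epoxide of F3 (oxirane on the ring C-1/C-2 bond, oxygen trans to the acyloxymethyl group) | COC(=O)C[C@@](C)(O[Si](C)(C)C)CC(=O)OC[C@]1(C)CC(O[Si](C)(C)C)=CC2(C)O[C@@]12/C=C/C(C)=C\C(=O)OCC=C
F5 | step 10 | prop-2-en-1-yl (2Z,4E)-5-[(3RS,6R)-3-bromo-6-({[(3R)-3-hydroxy-5-methoxy-3-methyl-5-oxopentanoyl]oxy}methyl)-2,6-dimethylcyclohex-1-en-1-yl]-3-methylpenta-2,4-dienoate | COC(=O)C[C@@](C)(O)CC(=O)OC[C@]1(C)CCC(Br)C(C)=C1/C=C/C(C)=C\C(=O)OCC=C
F6 | step 10 | prop-2-en-1-yl (2Z,4E)-5-[(6R)-6-({[(3R)-3-hydroxy-5-methoxy-3-methyl-5-oxopentanoyl]oxy}methyl)-2,6-dimethylcyclohexa-1,3-dien-1-yl]-3-methylpenta-2,4-dienoate | COC(=O)C[C@@](C)(O)CC(=O)OC[C@]1(C)CC=CC(C)=C1/C=C/C(C)=C\C(=O)OCC=C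
F7 | step 10 | 1,4-endoperoxide of F6 (2,3-dioxabicyclo[2.2.2]oct-5-ene; peroxide bridge trans to the acyloxymethyl group) | COC(=O)C[C@@](C)(O)CC(=O)OC[C@]1(C)CC2C=C(C)[C@]1(OO2)/C=C/C(C)=C\C(=O)OCC=C
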